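Double product born at the end of a run cannot have isomerised, while double product born at the start has had the whole 20 s.

    substrate + reagent → mono adduct (k1 = 704 M⁻¹ s⁻¹)
    double product → over-reaction product (k2 = 2.42 × 10⁻⁵ s⁻¹)
    double product ⇌ isomer of the product (K3 = 3.1, k3 = 0.0382 s⁻¹)
    reagent + mono adduct → double product (k4 = 894 M⁻¹ s⁻¹)

| setting | Wednesday's | Monday's | Saturday's |
|---|---|---|---|
| substrate | 0.50 mM | 0.80 mM | 1.2 mM |
| reagent | 0.550 mM | 0.550 mM | 0.550 mM |
| time | 20 s | 20 s | 20 s |

1. share of double product in all that became double product or isomer of the product for Wednesday's, Monday's, Saturday's, in this order
2. how that number moves from the first to the last of them (falls all the way / hardly changes / rises all the way / falls, then rises / rises, then falls)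

- the share counts what is present at the end, not what went on to other products
- "hardly changes" means that all values lie within two and a half points (for a concentration: within two and a half percent of the largest)
- run time (Wednesday's): 20 s

The isomerisation relaxes both ways at once, so its rate constant is the forward constant plus the forward constant over 3.1. I multiply that sum by the run time and call the product the relaxation number, 1.01: how many relaxation times the run holds. The equilibrium share of double product is 24.4 %. I leave the over-reaction aside, because its constant is far smaller than the forward constant of the isomerisation. Double product present from the first instant therefore ends, by this estimate, at a share of 51.9 %, and anything born later stands above that.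

But the charge of substrate stands nowhere in the relaxation number, so it gives a floor and not a row. One number is not enough. I need a second clock, the time of reagent's first encounter, the inverse of the first step's constant times c(substrate) as charged. Reagent is the limiting reagent even in Wednesday's flask, which needs 1.00 mM to carry all its substrate through to double product and holds 0.550 mM. The clock is 2.84 s in Wednesday's flask and a shorter 1.18 s in Saturday's. Taking each clock off the run gives 56.2 % for Wednesday's and 53.6 % for Saturday's. That is a fall of 2.6 percentage points, right at the margin, and I commit to a fall.

The forecast starts higher than I do, with 59 %, 56 % and 54.6 %, and says it falls all the way, since "More substrate uses up the reagent sooner, so the double product forms earlier and has longer to isomerise".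

The flask gives 58.8 %, 55.8 % and 54.4 %, so the share falls all the way and stays above the floor. In Wednesday's flask at 20.0 s, double product is made at 0.0989 of the rate at which it is used up, each step taken net. Read backwards through the relaxation number, Wednesday's share is the one that double product all of a single age would show at an effective age of 15.6 s. Saturday's share, read the same way, gives an effective age of 18.3 s.

The numbers of this flask stand for no real mixture; the flask was simulated.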